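## Retrosynthetic overview

- Target ⇒ one global hydrogenolysis (21 benzyl ethers, two C8–Br caps) of a perbenzylated, doubly C8-brominated trimer.
- Trimer ⇒ C4(middle)–C8(lower) bond: a 4β-(2-ethoxyethoxy) dimer is ionised to its ring-A quinone-methide cation and captured by perbenzylated epicatechin gallate.
- Dimer ⇒ C4(upper)–C6(middle) bond (key step): DDQ hydride abstraction dearomatises ring A of an 8-bromo monomer to a quinone-methide oxocarbenium ion. A second 8-bromo monomer that already carries the C4 ether traps it in the same flask through C6; bromine at C8 forces the 4→6 mode, and the upper unit needs no leaving group.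
- Both monomers ⇒ perbenzylated epicatechin gallate (NBS for the upper unit; DDQ/2-ethoxyethanol, then NBS, for the middle unit) ⇒ tetra-O-benzyl-(−)-epicatechin + tri-O-benzylgallic acid (Steglich ester).
- No ring is built: rings A, B and C and the C2/C3 stereocentres of all three units come from the monomer. Only the two C4 stereocentres are created, upper–middle bond first, middle–lower bond second.

Assumption: the target is read as epicatechin-3-O-gallate-(4β→6)-epicatechin-3-O-gallate-(4β→8)-epicatechin-3-O-gallate (all units 2R,3R; "α" is the face of the 2-aryl and 3-acyloxy groups, "β" the opposite face), and 1 and 2 are bought as catalogue compounds.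

## Route

Step 1
Reactants: 1 5,7,3',4'-tetra-O-benzyl-(−)-epicatechin; 2 3,4,5-tris(benzyloxy)benzoic acid (1.2 equiv)
Product: 3 hepta-O-benzyl-(−)-epicatechin 3-O-gallate
Conditions: DCC (1.3 equiv), DMAP (0.2 equiv), CH2Cl2, 0 °C to rt, 16 h
Reagents that add atoms: none
Why: Steglich esterification: DCC converts acid 2 into its O-acylisourea and DMAP relays the acyl group to the hindered axial 3-hydroxyl of 1, while the two existing stereocentres (2R,3R, bought in 1) are not touched.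

Step 2
Reactants: 3 hepta-O-benzyl-(−)-epicatechin 3-O-gallate
Product: 5 4β-(2-ethoxyethoxy)-hepta-O-benzyl-epicatechin 3-O-gallate, via quinone-methide oxocarbenium ion 4 (not isolated)
Conditions: DDQ (2 equiv), EtOCH2CH2OH (5 equiv), CH2Cl2, rt
Reagents that add atoms: 2-ethoxyethanol, CCOCCO
Why: DDQ benzylic oxidation: hydride abstraction from C4 dearomatises ring A to the benzyloxy-stabilised para-quinone-methide oxocarbenium ion 4, which the alcohol captures from the β face, anti to the 3α-galloyloxy group (acyloxonium participation), setting C4 as 4β-alkoxy (4S, 3,4-trans) and restoring aromaticity.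

Step 3
Reactants: 5 4β-(2-ethoxyethoxy)-hepta-O-benzyl-epicatechin 3-O-gallate
Product: 6 8-bromo-4β-(2-ethoxyethoxy)-hepta-O-benzyl-epicatechin 3-O-gallate
Conditions: NBS (1.0 equiv), CH2Cl2, −40 °C to 0 °C
Reagents that add atoms: N-bromosuccinimide, O=C1CCC(=O)N1Br
Why: Electrophilic aromatic bromination: ring A is the only trialkoxy-activated ring and C8 is its kinetically preferred position (C6 is shielded by the C5 benzyloxy group and the pseudo-axial C4 ether), and because only neutral succinimide is formed the acid-labile C4 ether and all three stereocentres survive.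

Step 4
Reactants: 3 hepta-O-benzyl-(−)-epicatechin 3-O-gallate
Product: 7 8-bromo-hepta-O-benzyl-(−)-epicatechin 3-O-gallate
Conditions: NBS (1.0 equiv), CH2Cl2, −40 °C to 0 °C
Reagents that add atoms: N-bromosuccinimide, O=C1CCC(=O)N1Br
Why: Electrophilic aromatic bromination: C8 is the kinetically preferred position of 5,7-dibenzyloxyflavans with one equivalent of NBS at low temperature, so the C8 cap goes on without touching ring B, the galloyl ring or any stereocentre.

Step 5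
Reactants: 7 8-bromo-hepta-O-benzyl-(−)-epicatechin 3-O-gallate (1 equiv, added slowly); 6 8-bromo-4β-(2-ethoxyethoxy)-hepta-O-benzyl-epicatechin 3-O-gallate (3 equiv)
Product: 9 8-bromo-hepta-O-benzyl-epicatechin 3-O-gallate-(4β→6)-8-bromo-4β-(2-ethoxyethoxy)-hepta-O-benzyl-epicatechin 3-O-gallate, via brominated quinone-methide oxocarbenium ion 8 (not isolated)
Conditions: DDQ (1.05 equiv), 4 Å molecular sieves, anhydrous CH2Cl2, 0 °C to rt; 7 and DDQ added from two syringes over 2 h to 6; excess 6 recovered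
Reagents that add atoms: none
Why: Proposed new method: DDQ removes the pseudo-axial C4 hydride of 7 to give the ring-A-dearomatised quinone-methide oxocarbenium ion 8 (ion pair with the DDQ hydroquinone monoanion), and because no alcohol is present and both 7 and DDQ are kept at low stationary concentration the only competent π-nucleophile is C6 of 6 (C8 blocked by Br; its C4–H is pseudo-equatorial and α-alkoxylated, hence slow toward DDQ), which attacks the β face anti to the participating 3α-galloyloxy group so that rearomatisation leaves the new C4 stereocentre β (3,4-trans) with 4→6 connectivity; closest known reaction types: DDQ-mediated cross-dehydrogenative benzylic C–H arylation with electron-rich arenes and the DDQ/alcohol C4 oxidation of benzylated flavan-3-ols used in step 2.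

Step 6
Reactants: 9 8-bromo-hepta-O-benzyl-epicatechin 3-O-gallate-(4β→6)-8-bromo-4β-(2-ethoxyethoxy)-hepta-O-benzyl-epicatechin 3-O-gallate; 3 hepta-O-benzyl-(−)-epicatechin 3-O-gallate (3.5 equiv)
Product: 11 8-bromo-hepta-O-benzyl-epicatechin 3-O-gallate-(4β→6)-8-bromo-hepta-O-benzyl-epicatechin 3-O-gallate-(4β→8)-hepta-O-benzyl-epicatechin 3-O-gallate, via dimer quinone-methide oxocarbenium ion 10 (not isolated)
Conditions: Me3SiOSO2CF3 (0.3 equiv), CH2Cl2, −40 °C; Et3N quench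
Reagents that add atoms: none
Why: Lewis-acid SN1 (Friedel–Crafts-type) flavan C4 arylation: the silyl triflate ionises the 2-ethoxyethyl ether of 9 to the ring-A-dearomatised cation 10, whose own rings A are blocked or bromine-deactivated, and the most nucleophilic site on offer, C8 of excess 3, adds from the β face anti to the 3α-galloyloxy group, giving the 4β→8 bond (3,4-trans) at −40 °C where existing interflavan bonds do not ionise.

Step 7
Reactants: 11 8-bromo-hepta-O-benzyl-epicatechin 3-O-gallate-(4β→6)-8-bromo-hepta-O-benzyl-epicatechin 3-O-gallate-(4β→8)-hepta-O-benzyl-epicatechin 3-O-gallate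
Product: 12 epicatechin 3-O-gallate-(4β→6)-epicatechin 3-O-gallate-(4β→8)-epicatechin 3-O-gallate (CNP0183218.1)
Conditions: H2 (1 atm), Pd(OH)2 on carbon, Et3N (2.0 equiv), THF/MeOH/H2O, rt; Sephadex LH-20
Reagents that add atoms: none
Why: Heterogeneous hydrogenolysis cleaves all 21 benzyl aryl ethers and hydrodebrominates both C8–Br caps in one operation while Et3N traps the HBr that would otherwise cleave the acid-labile interflavan bonds; the non-benzylic C3 gallate esters and all eight stereocentres are unaffected.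

## Compound list

1 | 5,7,3',4'-tetra-O-benzyl-(−)-epicatechin; (2R,3R)-5,7-bis(benzyloxy)-2-[3,4-bis(benzyloxy)phenyl]chroman-3-ol | O(Cc1ccccc1)c1cc(OCc3ccccc3)c2c(c1)O[C@H](c1ccc(OCc3ccccc3)c(OCc3ccccc3)c1)[C@H](O)C2 | starting material

2 | 3,4,5-tris(benzyloxy)benzoic acid (tri-O-benzylgallic acid) | OC(=O)c1cc(OCc2ccccc2)c(OCc2ccccc2)c(OCc2ccccc2)c1 | starting material

3 | hepta-O-benzyl-(−)-epicatechin 3-O-gallate; (2R,3R)-5,7-bis(benzyloxy)-2-[3,4-bis(benzyloxy)phenyl]chroman-3-yl 3,4,5-tris(benzyloxy)benzoate | O(Cc1ccccc1)c1cc(OCc3ccccc3)c2c(c1)O[C@H](c1ccc(OCc3ccccc3)c(OCc3ccccc3)c1)[C@H](OC(=O)c1cc(OCc3ccccc3)c(OCc3ccccc3)c(OCc3ccccc3)c1)C2 | intermediate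

4 | C4 cation of 3 drawn as the ring-A para-quinone methide 7-benzyloxonium ion (2R,3R; not isolated; counter-ion DDQ hydroquinone monoanion) | C(c1ccccc1)[O+]=C1C=C(OCc3ccccc3)C=2C(=C1)O[C@H](c1ccc(OCc3ccccc3)c(OCc3ccccc3)c1)[C@H](OC(=O)c1cc(OCc3ccccc3)c(OCc3ccccc3)c(OCc3ccccc3)c1)C=2 | intermediate

5 | (2R,3R,4S)-5,7-bis(benzyloxy)-2-[3,4-bis(benzyloxy)phenyl]-4-(2-ethoxyethoxy)chroman-3-yl 3,4,5-tris(benzyloxy)benzoate (2α-aryl, 3α-acyloxy, 4β-alkoxy) | O(Cc1ccccc1)c1cc(OCc3ccccc3)c2c(c1)O[C@H](c1ccc(OCc3ccccc3)c(OCc3ccccc3)c1)[C@H](OC(=O)c1cc(OCc3ccccc3)c(OCc3ccccc3)c(OCc3ccccc3)c1)[C@H]2OCCOCC | intermediate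

6 | (2R,3R,4S)-8-bromo-5,7-bis(benzyloxy)-2-[3,4-bis(benzyloxy)phenyl]-4-(2-ethoxyethoxy)chroman-3-yl 3,4,5-tris(benzyloxy)benzoate (2α-aryl, 3α-acyloxy, 4β-alkoxy) | O(Cc1ccccc1)c1cc(OCc3ccccc3)c2c(c1Br)O[C@H](c1ccc(OCc3ccccc3)c(OCc3ccccc3)c1)[C@H](OC(=O)c1cc(OCc3ccccc3)c(OCc3ccccc3)c(OCc3ccccc3)c1)[C@H]2OCCOCC | intermediate

7 | 8-bromo derivative of 3; (2R,3R)-8-bromo-5,7-bis(benzyloxy)-2-[3,4-bis(benzyloxy)phenyl]chroman-3-yl 3,4,5-tris(benzyloxy)benzoate | O(Cc1ccccc1)c1cc(OCc3ccccc3)c2c(c1Br)O[C@H](c1ccc(OCc3ccccc3)c(OCc3ccccc3)c1)[C@H](OC(=O)c1cc(OCc3ccccc3)c(OCc3ccccc3)c(OCc3ccccc3)c1)C2 | intermediate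

8 | C4 cation of 7 drawn as the ring-A para-quinone methide 7-benzyloxonium ion (2R,3R; not isolated; counter-ion DDQ hydroquinone monoanion) | C(c1ccccc1)[O+]=C1C=C(OCc3ccccc3)C=2C(=C1Br)O[C@H](c1ccc(OCc3ccccc3)c(OCc3ccccc3)c1)[C@H](OC(=O)c1cc(OCc3ccccc3)c(OCc3ccccc3)c(OCc3ccccc3)c1)C=2 | intermediate

9 | protected dimer: C4 of the upper 8-bromo unit bonded β to C6 of the middle 8-bromo unit, which carries 4β-OCH2CH2OEt; both units 2α-aryl, 3α-galloyloxy, 3,4-trans | O(Cc1ccccc1)c1cc(OCc3ccccc3)c2c(c1Br)O[C@H](c1ccc(OCc3ccccc3)c(OCc3ccccc3)c1)[C@H](OC(=O)c1cc(OCc3ccccc3)c(OCc3ccccc3)c(OCc3ccccc3)c1)[C@H]2c1c(OCc3ccccc3)c(Br)c2c(c1OCc3ccccc3)[C@H](OCCOCC)[C@@H](OC(=O)c1cc(OCc3ccccc3)c(OCc3ccccc3)c(OCc3ccccc3)c1)[C@@H](c1ccc(OCc3ccccc3)c(OCc3ccccc3)c1)O2 | intermediate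

10 | C4 cation of the middle unit of 9 drawn as its ring-A para-quinone methide 7-benzyloxonium ion (not isolated; counter-ion triflate) | O(Cc1ccccc1)c1cc(OCc3ccccc3)c2c(c1Br)O[C@H](c1ccc(OCc3ccccc3)c(OCc3ccccc3)c1)[C@H](OC(=O)c1cc(OCc3ccccc3)c(OCc3ccccc3)c(OCc3ccccc3)c1)[C@H]2C1C(=[O+]Cc3ccccc3)C(Br)=C2C(C=1OCc3ccccc3)=C[C@@H](OC(=O)c1cc(OCc3ccccc3)c(OCc3ccccc3)c(OCc3ccccc3)c1)[C@@H](c1ccc(OCc3ccccc3)c(OCc3ccccc3)c1)O2 | intermediate

11 | protected trimer: upper (8-Br) C4β→C6 middle (8-Br), middle C4β→C8 lower; 21 benzyl ethers; every unit 2α-aryl, 3α-galloyloxy | O(Cc1ccccc1)c1cc(OCc3ccccc3)c2c(c1Br)O[C@H](c1ccc(OCc3ccccc3)c(OCc3ccccc3)c1)[C@H](OC(=O)c1cc(OCc3ccccc3)c(OCc3ccccc3)c(OCc3ccccc3)c1)[C@H]2c1c(OCc3ccccc3)c(Br)c2c(c1OCc3ccccc3)[C@H](c1c(OCc3ccccc3)cc(OCc3ccccc3)c4c1O[C@H](c1ccc(OCc3ccccc3)c(OCc3ccccc3)c1)[C@H](OC(=O)c1cc(OCc3ccccc3)c(OCc3ccccc3)c(OCc3ccccc3)c1)C4)[C@@H](OC(=O)c1cc(OCc3ccccc3)c(OCc3ccccc3)c(OCc3ccccc3)c1)[C@@H](c1ccc(OCc3ccccc3)c(OCc3ccccc3)c1)O2 | intermediate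

12 | epicatechin 3-O-gallate-(4β→6)-epicatechin 3-O-gallate-(4β→8)-epicatechin 3-O-gallate (CNP0183218.1) | O=C(O[C@@H]1[C@@H](c2c(O)cc3c(c2O)[C@H](c2c(O)cc(O)c4c2O[C@H](c2ccc(O)c(O)c2)[C@H](OC(=O)c2cc(O)c(O)c(O)c2)C4)[C@@H](OC(=O)c2cc(O)c(O)c(O)c2)[C@@H](c2ccc(O)c(O)c2)O3)c2c(O)cc(O)cc2O[C@@H]1c1ccc(O)c(O)c1)c1cc(O)c(O)c(O)c1 | target

## Step count and risk

Total step count: 7. Longest linear sequence: 6 (1 → 3 → 5 → 6 → 9 → 11 → 12; step 4, 3 → 7, is the one-step branch).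

Steps most likely to fail:

Step 5 (oxidative 4→6 coupling). The cation may recombine with the DDQ hydroquinone anion, 7 may homocouple through its own C6, DDQ may over-oxidise 6 at C4, or the bromine-deactivated C6 of 6 may simply be too slow. The fallback replaces the oxidative union by orthogonal leaving-group activation and sets out from 6. Exchange of the C4 ether with 2,6-dimethylbenzenethiol (BF3·OEt2 0.2 equiv, CH2Cl2, −78 °C) gives 8-bromo-4β-(2,6-dimethylphenylthio)-hepta-O-benzyl-epicatechin 3-O-gallate F1. A second portion of 6 is then ionised with BF3·OEt2 to cation 8 in the presence of F1 (2.5 equiv), whose hindered thioether is inert to the hard Lewis acid and whose only free ring-A position is C6. This gives the (4β→6) dimer 4β-(2,6-dimethylphenylthio) ether F2. Soft activation of F2 with N-iodosuccinimide in the presence of 3 (3 equiv, CH2Cl2, −20 °C) forms the 4β→8 bond and comes back to the route at 11, so steps 4, 5 and 6 are all replaced.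

Step 6 (coupling of the hindered dimer cation with a galloylated nucleophile). The 3-O-galloyl nucleophile 3 is bulky and slightly deactivated, so the reaction may be slow enough for 4→6 attack or interflavan scrambling to appear. The fallback changes the nucleophile and moves the third galloylation to the end; it sets out from 9. Coupling of 9 with the smaller and more reactive C8 nucleophile 1 (4 equiv; Me3SiOSO2CF3, CH2Cl2, −40 °C) gives the trimer with a free lower 3-hydroxyl F3. Steglich esterification of F3 with 2 (DCC, DMAP cat., CH2Cl2) comes back to the route at 11.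

Step 7 (23 hydrogenolytic events on one acid- and air-sensitive molecule). Bromide may poison the catalyst, and local HBr may cleave interflavan bonds before debenzylation is complete. The fallback separates the two reductions and sets out from 11. Radical-chain hydrodebromination (n-Bu3SnH 2.5 equiv, AIBN cat., toluene, 80 °C) gives the bromine-free heneicosa-O-benzyl trimer F4. F4 is then debenzylated under strictly neutral conditions (H2, Pd(OH)2 on carbon, THF/MeOH/H2O) and comes back to the route at 12.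

## Further compounds

F1 | step 5 | 8-bromo-4β-(2,6-dimethylphenylthio)-hepta-O-benzyl-epicatechin 3-O-gallate | O(Cc1ccccc1)c1cc(OCc3ccccc3)c2c(c1Br)O[C@H](c1ccc(OCc3ccccc3)c(OCc3ccccc3)c1)[C@H](OC(=O)c1cc(OCc3ccccc3)c(OCc3ccccc3)c(OCc3ccccc3)c1)[C@H]2Sc1c(C)cccc1C

F2 | step 5 | 8-bromo-hepta-O-benzyl-epicatechin 3-O-gallate-(4β→6)-8-bromo-4β-(2,6-dimethylphenylthio)-hepta-O-benzyl-epicatechin 3-O-gallate | O(Cc1ccccc1)c1cc(OCc3ccccc3)c2c(c1Br)O[C@H](c1ccc(OCc3ccccc3)c(OCc3ccccc3)c1)[C@H](OC(=O)c1cc(OCc3ccccc3)c(OCc3ccccc3)c(OCc3ccccc3)c1)[C@H]2c1c(OCc3ccccc3)c(Br)c2c(c1OCc3ccccc3)[C@H](Sc1c(C)cccc1C)[C@@H](OC(=O)c1cc(OCc3ccccc3)c(OCc3ccccc3)c(OCc3ccccc3)c1)[C@@H](c1ccc(OCc3ccccc3)c(OCc3ccccc3)c1)O2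

F3 | step 6 | protected trimer as 11 but with a free 3-hydroxyl on the lower unit (no lower galloyl group) | O(Cc1ccccc1)c1cc(OCc3ccccc3)c2c(c1Br)O[C@H](c1ccc(OCc3ccccc3)c(OCc3ccccc3)c1)[C@H](OC(=O)c1cc(OCc3ccccc3)c(OCc3ccccc3)c(OCc3ccccc3)c1)[C@H]2c1c(OCc3ccccc3)c(Br)c2c(c1OCc3ccccc3)[C@H](c1c(OCc3ccccc3)cc(OCc3ccccc3)c4c1O[C@H](c1ccc(OCc3ccccc3)c(OCc3ccccc3)c1)[C@H](O)C4)[C@@H](OC(=O)c1cc(OCc3ccccc3)c(OCc3ccccc3)c(OCc3ccccc3)c1)[C@@H](c1ccc(OCc3ccccc3)c(OCc3ccccc3)c1)O2

F4 | step 7 | bromine-free heneicosa-O-benzyl trimer (11 with H in place of both Br) | O(Cc1ccccc1)c1cc(OCc3ccccc3)c2c(c1)O[C@H](c1ccc(OCc3ccccc3)c(OCc3ccccc3)c1)[C@H](OC(=O)c1cc(OCc3ccccc3)c(OCc3ccccc3)c(OCc3ccccc3)c1)[C@H]2c1c(OCc3ccccc3)cc2c(c1OCc3ccccc3)[C@H](c1c(OCc3ccccc3)cc(OCc3ccccc3)c4c1O[C@H](c1ccc(OCc3ccccc3)c(OCc3ccccc3)c1)[C@H](OC(=O)c1cc(OCc3ccccc3)c(OCc3ccccc3)c(OCc3ccccc3)c1)C4)[C@@H](OC(=O)c1cc(OCc3ccccc3)c(OCc3ccccc3)c(OCc3ccccc3)c1)[C@@H](c1ccc(OCc3ccccc3)c(OCc3ccccc3)c1)O2
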